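**Retrosynthetic overview**
1. Locants (germacranolide numbering): C1=C10 ring olefin, C3 ketone, C4 CH(CH3), C6 lactone O–CH, C7 ring-fusion CH, C8 acyloxy CH; C11, C12, C13 are the α-carbon, carbonyl and exocyclic CH2 of the lactone. Ring A is the cyclodecene, ring B the lactone.
2. Late stage: the C3 ketone comes from a silyl-protected carbinol; ring A from ring-closing metathesis (RCM) forming the (Z)-C1=C10 olefin on a monocyclic lactone; C12=O from allylic oxidation of a 3-methyleneoxolane; the C8 ester from Yamaguchi acylation with the separately made (E)-acid.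
3. Key disconnection: ring B through the C7–C11 bond. Cp2TiCl opens an acyclic C7–C8 epoxide whose O6 carries a propargyl group; 5-exo-dig closure of the C7 radical gives ring B, the C7 stereocentre, the C11=C13 methylene and the free C8 hydroxyl in one operation.
4. Enabling feature: C7 lies between two oxygenated carbons (C6–O of ring B, C8–O of the ester) in an anti-1,3 relationship, so the C6–C7–C8 triad is a masked Sharpless (E)-2,3-epoxy alcohol, and the five ring-B atoms O–C12–C11–C7–C6 map onto a propargyl ether on O6.
5. The epoxy ether is built from ethyl (E)-4-oxobut-2-enoate (C1–C6: allylboration, anti cuprate addition) and 2-methylpent-1-en-4-yne (C7–C10) by ynone formation, Noyori reduction (C6), Red-Al and Sharpless epoxidation (C8). Ring order: B as oxolane, then lactone carbonyl, then A.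

Key step: step 11

Remark: the (S)-C3 carbinol set in step 1 is a temporary stereocentre that steers C4 and is oxidised to the ketone in step 19; the carbinol centre of 20 is racemic and is erased in step 13.

**Route**

Step 1
Reactants: 1 ethyl (E)-4-oxobut-2-enoate
Product: 2 ethyl (2E,4S)-4-hydroxyhepta-2,6-dienoate
Conditions: (−)-Ipc2B(allyl) (1 M in pentane, 1.2 equiv), Et2O, −78 °C; then NaBO3·4H2O, THF/H2O, rt
Reagents that add atoms: (−)-B-allyldiisopinocampheylborane, C=CCB([C@@H]1C[C@@H]2C[C@H]([C@H]1C)C2(C)C)[C@@H]1C[C@@H]2C[C@H]([C@H]1C)C2(C)C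
Why: Brown allylboration through a closed chair transition state adds the allyl group 1,2 to the Si face of the aldehyde, which should set the (S)-C3 carbinol and leave the enoate untouched.

Step 2
Reactants: 2 ethyl (2E,4S)-4-hydroxyhepta-2,6-dienoate
Product: 3 ethyl (2E,4S)-4-[(tert-butyldimethylsilyl)oxy]hepta-2,6-dienoate
Conditions: TBSCl, imidazole, DMF, rt
Reagents that add atoms: tert-butyldimethylsilyl chloride, CC(C)(C)[Si](C)(C)Cl
Why: Standard silylation of a secondary alcohol gives the C3 protecting group carried to the end and the bulky γ-substituent needed for the next step.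

Step 3
Reactants: 3 ethyl (2E,4S)-4-[(tert-butyldimethylsilyl)oxy]hepta-2,6-dienoate
Product: 5 ethyl (3R,4S)-4-[(tert-butyldimethylsilyl)oxy]-3-methylhept-6-enoate, via silyl ketene acetal 4 (not isolated)
Conditions: CuI, MeLi (Me2CuLi), TMSCl, THF, −78 °C; then aq. NH4Cl
Reagents that add atoms: lithium dimethylcuprate, [Li+].C[Cu-]C
Why: Silyl-chloride-accelerated conjugate addition of a Gilman cuprate to an (E)-γ-silyloxy enoate should proceed anti to the γ-oxygen (C–O bond antiperiplanar to the forming bond, γ-hydrogen eclipsing the olefin), setting (R)-C4 from (S)-C3 before the ketene acetal is hydrolysed on work-up.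

Step 4
Reactants: 5 ethyl (3R,4S)-4-[(tert-butyldimethylsilyl)oxy]-3-methylhept-6-enoate
Product: 6 (3R,4S)-4-[(tert-butyldimethylsilyl)oxy]-N-methoxy-N,3-dimethylhept-6-enamide
Conditions: MeNHOMe·HCl, i-PrMgCl, THF, −20 → 0 °C
Reagents that add atoms: N,O-dimethylhydroxylamine hydrochloride, CNOC.Cl
Why: Direct ester-to-Weinreb-amide conversion by the magnesium amide touches no stereocentre because C4 is β to the carbonyl.

Step 5
Reactants: 7 3-chloro-2-methylprop-1-ene; 8 ethynylmagnesium bromide
Product: 9 2-methylpent-1-en-4-yne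
Conditions: CuCl (5 mol %), THF, 45 °C; fractional distillation (or use as a dried THF solution)
Reagents that add atoms: none
Why: Copper-catalysed coupling of an alkynyl Grignard reagent with an allylic chloride gives the skipped enyne, and SN2 and SN2' attack on the methallyl unit lead to the same product.

Step 6
Reactants: 6 (3R,4S)-4-[(tert-butyldimethylsilyl)oxy]-N-methoxy-N,3-dimethylhept-6-enamide; 9 2-methylpent-1-en-4-yne
Product: 11 (8R,9S)-9-[(tert-butyldimethylsilyl)oxy]-2,8-dimethyldodeca-1,11-dien-4-yn-6-one, via lithium acetylide 10 (not isolated)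
Conditions: 9, n-BuLi, THF, −78 °C; then 6, −78 → 0 °C; aq. NH4Cl
Reagents that add atoms: none
Why: Acylation of a lithium acetylide by a Weinreb amide stops at the ketone because the chelated tetrahedral adduct survives until the quench.

Step 7
Reactants: 11 (8R,9S)-9-[(tert-butyldimethylsilyl)oxy]-2,8-dimethyldodeca-1,11-dien-4-yn-6-one
Product: 12 (6R,8R,9S)-9-[(tert-butyldimethylsilyl)oxy]-2,8-dimethyldodeca-1,11-dien-4-yn-6-ol
Conditions: Ru[(R,R)-TsDPEN](p-cymene) (2 mol %, base-free amido complex), i-PrOH, rt
Reagents that add atoms: none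
Why: Noyori asymmetric transfer hydrogenation of an ynone, with the alkynyl group in the position of the aryl group of the usual model, should give the (R)-propargylic alcohol (C6) under neutral conditions that do not isomerise the skipped enyne.

Step 8
Reactants: 12 (6R,8R,9S)-9-[(tert-butyldimethylsilyl)oxy]-2,8-dimethyldodeca-1,11-dien-4-yn-6-ol
Product: 13 (4E,6R,8R,9S)-9-[(tert-butyldimethylsilyl)oxy]-2,8-dimethyldodeca-1,4,11-trien-6-ol
Conditions: NaAlH2(OCH2CH2OCH3)2 (Red-Al), THF, 0 °C → rt; Rochelle salt work-up
Reagents that add atoms: none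
Why: Hydroxyl-directed trans-hydroalumination of a propargylic alcohol gives only the (E)-allylic alcohol and leaves the isolated olefins alone.

Step 9
Reactants: 13 (4E,6R,8R,9S)-9-[(tert-butyldimethylsilyl)oxy]-2,8-dimethyldodeca-1,4,11-trien-6-ol
Product: 14 (4R,5R,6R,8R,9S)-9-[(tert-butyldimethylsilyl)oxy]-4,5-epoxy-2,8-dimethyldodeca-1,11-dien-6-ol
Conditions: Ti(OiPr)4 (0.2 equiv), D-(−)-diisopropyl tartrate (0.25 equiv), t-BuOOH (2 equiv), 4 Å MS, CH2Cl2, −20 °C
Reagents that add atoms: tert-butyl hydroperoxide, CC(C)(C)OO
Why: Sharpless asymmetric epoxidation in the matched sense for an (R)-configured secondary (E)-allylic alcohol should epoxidise only the allylic olefin and give the anti (erythro) epoxy alcohol, fixing the C8–O configuration that the target keeps.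

Step 10
Reactants: 14 (4R,5R,6R,8R,9S)-9-[(tert-butyldimethylsilyl)oxy]-4,5-epoxy-2,8-dimethyldodeca-1,11-dien-6-ol
Product: 15 prop-2-yn-1-yl ether of 14 at the C6 hydroxyl
Conditions: NaH, propargyl bromide, Bu4NI (cat.), THF, 0 °C → rt
Reagents that add atoms: propargyl bromide, C#CCBr
Why: Williamson etherification with a reactive propargylic halide under aprotic conditions should outrun Payne rearrangement of the epoxy alkoxide and changes no stereocentre.

Step 11
Reactants: 15 prop-2-yn-1-yl ether of 14 at the C6 hydroxyl
Product: 17 (1R)-1-[(2R,3R)-2-[(2R,3S)-3-[(tert-butyldimethylsilyl)oxy]-2-methylhex-5-en-1-yl]-4-methylideneoxolan-3-yl]-3-methylbut-3-en-1-ol, via titanocene alkoxide 16 (not isolated)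
Conditions: Cp2TiCl2 (2.5 equiv), Zn dust, THF, rt (green Cp2TiCl); added over 2 h to 15 (0.02 M, THF, rt); then 1 M HCl
Reagents that add atoms: none
Why: Cp2TiCl (trivalent titanium) binds the epoxide of 15 and, by inner-sphere electron transfer, homolyses the C7–O bond to a C7 radical carrying a C8 titanoxy group; this radical adds to the internal alkyne carbon of the propargyl ether (C7–C11 bond), and the C13 vinyl radical is quenched by hydrogen abstraction from THF or by capture with a second Cp2TiCl and protonolysis, leaving alkoxide 16 for acidic hydrolysis. The closest known reaction type is the Cp2TiCl-mediated reductive epoxide opening/radical cyclization of propargyl ethers of 2,3-epoxy alcohols to 4-(1-hydroxyalkyl)-3-methyleneoxolanes, the radical precursors of α-methylene-γ-butyrolactones. Only one ring closes, ring B as its oxolane (O6–CH2–C11–C7–C6), in the 5-exo-dig mode. C7 is the one new stereocentre: its epoxide configuration is erased at the planar radical and it is re-set trans to the C5 chain on C6 through a chair-like transition state with the C6 substituent and the C8 branch both pseudo-equatorial, while C8 keeps the C–O bond from the Sharpless step and appears as the free carbinol. The step needs cleavage of the proximal C7–O rather than the distal C8–O bond and ring closure faster than further reduction of the C7 radical (which would end in β-elimination); the first should be favoured by chelation of titanium between the epoxide and the O6 ether oxygen and by the usual preference of 2,3-epoxy alcohol derivatives for the 1,3-dioxygenated radical, the second by slow addition that keeps Cp2TiCl scarce, and the other two olefins could only close 4-exo or 7-exo and should not compete. One operation thus delivers the C7–C11 bond, ring B, the C7 configuration, the C11=C13 methylene and the C8 hydroxyl ready for acylation.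

Step 12
Reactants: 18 tert-butyl acrylate; 19 acetaldehyde
Product: 20 tert-butyl 3-hydroxy-2-methylidenebutanoate (racemic)
Conditions: DABCO (0.5 equiv), dioxane/H2O, rt
Reagents that add atoms: none
Why: Morita–Baylis–Hillman reaction joins the acrylate α-carbon to the aldehyde, and the racemic carbinol centre is removed in the next step.

Step 13
Reactants: 20 tert-butyl 3-hydroxy-2-methylidenebutanoate (racemic)
Product: 22 tert-butyl (E)-2-(acetoxymethyl)but-2-enoate, via allylic acetate 21 (not isolated)
Conditions: Ac2O, pyridine, DMAP (cat.), CH2Cl2, 0 °C → rt; then DABCO (0.3 equiv), THF, 65 °C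
Reagents that add atoms: acetic anhydride, CC(=O)OC(C)=O
Why: Acetylation followed by DABCO-catalysed SN2'–SN2' (1,3) transposition of the allylic acetate should settle on the thermodynamically preferred trisubstituted (E)-olefin, with the methyl group trans to the ester.

Step 14
Reactants: 22 tert-butyl (E)-2-(acetoxymethyl)but-2-enoate
Product: 23 (E)-2-(acetoxymethyl)but-2-enoic acid
Conditions: TFA, CH2Cl2, 0 °C → rt
Reagents that add atoms: none
Why: Acidolysis of the tert-butyl ester with loss of isobutene leaves the allylic acetate and the olefin geometry intact.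

Step 15
Reactants: 17 the oxolane alcohol from step 11; 23 (E)-2-(acetoxymethyl)but-2-enoic acid
Product: 25 (E)-2-(acetoxymethyl)but-2-enoate ester of 17 at the C8 hydroxyl, via mixed anhydride 24 (not isolated)
Conditions: 23, 2,4,6-trichlorobenzoyl chloride, Et3N, THF, rt; then 17, DMAP (0.5 equiv), toluene, rt
Reagents that add atoms: none
Why: Yamaguchi esterification lets the hindered C8 alcohol attack the aliphatic carbonyl of the mixed anhydride under DMAP catalysis, with retention at C8 and with the stable tiglate-type (E) geometry preserved.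

Step 16
Reactants: 25 (E)-2-(acetoxymethyl)but-2-enoate ester of 17 at the C8 hydroxyl
Product: 26 α-methylene-γ-butyrolactone (the ring O–CH2 of 25 oxidised to the C12 carbonyl)
Conditions: CrO3 (15 equiv), pyridine (30 equiv), CH2Cl2, rt
Reagents that add atoms: chromium trioxide, O=[Cr](=O)=O
Why: Collins-type allylic oxidation should take the ring CH2, which is both allylic and α to the ether oxygen, to the lactone carbonyl much faster than it attacks the allylic positions of the terminal olefins or of the electron-poor side-chain enoate.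

Step 17
Reactants: 26 α-methylene-γ-butyrolactone
Product: 27 (3S)-3-[(tert-butyldimethylsilyl)oxy] analogue of the target (ring A closed, silylated C3 carbinol in place of the ketone)
Conditions: second-generation Hoveyda–Grubbs catalyst RuCl2(H2IMes)(=CH-C6H4-2-OiPr) (15 mol %), 1,4-benzoquinone (30 mol %), toluene (1 mM), 80 °C
Reagents that add atoms: none
Why: In this RCM the ruthenium carbene should form at the monosubstituted C1 olefin and close on the 1,1-disubstituted C10 olefin, the ten-membered ring accommodating only the (Z)-trisubstituted olefin comfortably under reversible metathesis, while closure on the electron-poor C11=C13 olefin would create a strained bridgehead olefin.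

Step 18
Reactants: 27 (3S)-3-[(tert-butyldimethylsilyl)oxy] analogue of the target
Product: 28 (3S)-3-hydroxy analogue of the target
Conditions: HF·pyridine, pyridine, THF, 0 °C → rt
Reagents that add atoms: none
Why: Buffered fluoride cleavage of the secondary silyl ether should spare the two esters, the allylic acetate and the conjugate acceptor.

Step 19
Reactants: 28 (3S)-3-hydroxy analogue of the target
Product: 29 CNP0265140.1 (target)
Conditions: Dess–Martin periodinane, NaHCO3, CH2Cl2, 0 °C → rt
Reagents that add atoms: none
Why: Dess–Martin oxidation of the homoallylic carbinol under buffered, non-enolising conditions should give the β,γ-unsaturated C3 ketone without migration of the C1=C10 olefin or epimerisation at C4.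

**Compound list**
1 | ethyl (E)-4-oxobut-2-enoate | CCOC(=O)/C=C/C=O | starting material
2 | ethyl (2E,4S)-4-hydroxyhepta-2,6-dienoate | C=CC[C@H](O)/C=C/C(=O)OCC | intermediate
3 | ethyl (2E,4S)-4-[(tert-butyldimethylsilyl)oxy]hepta-2,6-dienoate | C=CC[C@H](O[Si](C)(C)C(C)(C)C)/C=C/C(=O)OCC | intermediate
4 | ethyl trimethylsilyl ketene acetal of 5 | CCOC(O[Si](C)(C)C)=C[C@@H](C)[C@@H](O[Si](C)(C)C(C)(C)C)CC=C | intermediate (not isolated)
5 | ethyl (3R,4S)-4-[(tert-butyldimethylsilyl)oxy]-3-methylhept-6-enoate | CCOC(=O)C[C@@H](C)[C@@H](O[Si](C)(C)C(C)(C)C)CC=C | intermediate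
6 | (3R,4S)-4-[(tert-butyldimethylsilyl)oxy]-N-methoxy-N,3-dimethylhept-6-enamide | CON(C)C(=O)C[C@@H](C)[C@@H](O[Si](C)(C)C(C)(C)C)CC=C | intermediate
7 | 3-chloro-2-methylprop-1-ene | C=C(C)CCl | starting material
8 | ethynylmagnesium bromide | C#C[Mg]Br | starting material
9 | 2-methylpent-1-en-4-yne | C=C(C)CC#C | intermediate
10 | (4-methylpent-4-en-1-yn-1-yl)lithium | [Li]C#CCC(C)=C | intermediate (not isolated)
11 | (8R,9S)-9-[(tert-butyldimethylsilyl)oxy]-2,8-dimethyldodeca-1,11-dien-4-yn-6-one | C=C(C)CC#CC(=O)C[C@@H](C)[C@@H](O[Si](C)(C)C(C)(C)C)CC=C | intermediate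
12 | (6R,8R,9S)-9-[(tert-butyldimethylsilyl)oxy]-2,8-dimethyldodeca-1,11-dien-4-yn-6-ol | C=C(C)CC#C[C@H](O)C[C@@H](C)[C@@H](O[Si](C)(C)C(C)(C)C)CC=C | intermediate
13 | (4E,6R,8R,9S)-9-[(tert-butyldimethylsilyl)oxy]-2,8-dimethyldodeca-1,4,11-trien-6-ol | C=C(C)C/C=C/[C@H](O)C[C@@H](C)[C@@H](O[Si](C)(C)C(C)(C)C)CC=C | intermediate
14 | (4R,5R,6R,8R,9S)-9-[(tert-butyldimethylsilyl)oxy]-4,5-epoxy-2,8-dimethyldodeca-1,11-dien-6-ol (anti epoxy alcohol; epoxide carbons are C8 and C7 of the target) | C=C(C)C[C@H]1O[C@@H]1[C@H](O)C[C@@H](C)[C@@H](O[Si](C)(C)C(C)(C)C)CC=C | intermediate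
15 | prop-2-yn-1-yl ether of 14 at the C6 hydroxyl | C=C(C)C[C@H]1O[C@@H]1[C@H](OCC#C)C[C@@H](C)[C@@H](O[Si](C)(C)C(C)(C)C)CC=C | intermediate
16 | chlorotitanocene alkoxide of 17 (tetravalent titanium on the C8 oxygen) | C=C1CO[C@H](C[C@@H](C)[C@@H](O[Si](C)(C)C(C)(C)C)CC=C)[C@H]1[C@H](O[Ti](Cl)(C2C=CC=C2)C2C=CC=C2)CC(C)=C | intermediate (not isolated)
17 | (1R)-1-[(2R,3R)-2-[(2R,3S)-3-[(tert-butyldimethylsilyl)oxy]-2-methylhex-5-en-1-yl]-4-methylideneoxolan-3-yl]-3-methylbut-3-en-1-ol | C=C1CO[C@H](C[C@@H](C)[C@@H](O[Si](C)(C)C(C)(C)C)CC=C)[C@H]1[C@H](O)CC(C)=C | intermediate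
18 | tert-butyl acrylate | C=CC(=O)OC(C)(C)C | starting material
19 | acetaldehyde | CC=O | starting material
20 | tert-butyl 3-hydroxy-2-methylidenebutanoate (racemic) | CC(O)C(=C)C(=O)OC(C)(C)C | intermediate
21 | tert-butyl 3-acetoxy-2-methylidenebutanoate (racemic) | CC(OC(C)=O)C(=C)C(=O)OC(C)(C)C | intermediate (not isolated)
22 | tert-butyl (E)-2-(acetoxymethyl)but-2-enoate | C/C=C(/C(=O)OC(C)(C)C)COC(C)=O | intermediate
23 | (E)-2-(acetoxymethyl)but-2-enoic acid | C/C=C(/C(=O)O)COC(C)=O | intermediate
24 | mixed anhydride of 23 with 2,4,6-trichlorobenzoic acid | C/C=C(/C(=O)OC(=O)c1c(Cl)cc(Cl)cc1Cl)COC(C)=O | intermediate (not isolated)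
25 | (E)-2-(acetoxymethyl)but-2-enoate ester of 17 at the C8 hydroxyl (stereocentres as in 17) | C=C1CO[C@H](C[C@@H](C)[C@@H](O[Si](C)(C)C(C)(C)C)CC=C)[C@H]1[C@H](OC(=O)/C(=C/C)COC(C)=O)CC(C)=C | intermediate
26 | α-methylene-γ-butyrolactone: 25 with the ring O–CH2 oxidised to the C12 carbonyl (stereocentres as in 25) | C=C1C(=O)O[C@H](C[C@@H](C)[C@@H](O[Si](C)(C)C(C)(C)C)CC=C)[C@H]1[C@H](OC(=O)/C(=C/C)COC(C)=O)CC(C)=C | intermediate
27 | (3S)-3-[(tert-butyldimethylsilyl)oxy] analogue of the target (silylated C3 carbinol in place of the ketone; (Z)-C1=C10) | C=C1C(=O)O[C@@H]2C[C@@H](C)[C@@H](O[Si](C)(C)C(C)(C)C)C/C=C(/C)C[C@@H](OC(=O)/C(=C/C)COC(C)=O)[C@@H]12 | intermediate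
28 | (3S)-3-hydroxy analogue of the target | C=C1C(=O)O[C@@H]2C[C@@H](C)[C@@H](O)C/C=C(/C)C[C@@H](OC(=O)/C(=C/C)COC(C)=O)[C@@H]12 | intermediate
29 | CNP0265140.1 | C=C1C(=O)O[C@@H]2C[C@@H](C)C(=O)C/C=C(/C)C[C@@H](OC(=O)/C(=C/C)COC(C)=O)[C@@H]12 | target

**Totals and risks**
Total step count: 19. Longest linear sequence: 15 steps (steps 1–4, 6–11, 15–19, from ethyl (E)-4-oxobut-2-enoate).

Most likely to fail:

Step 17 (ring-closing metathesis). The ten-membered closure may be slow, so that intermolecular metathesis (oligomerisation), engagement of the C11=C13 olefin, or olefin migration by ruthenium hydrides takes over. Fallback: close ring A before the lactone carbonyl and the side-chain ester are present. It sets out from 17: RCM of the free homoallylic alcohol under the same high-dilution conditions should give the bicyclic methyleneoxolane cyclodecenol F1; Yamaguchi esterification with 23 should give the ester F2; Collins oxidation of the ring O–CH2 then rejoins the route at 27.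

Step 11 (key step). The distal C8–O bond may cleave instead (then 6-exo closure or deoxygenation); the C7 radical may be reduced before it cyclises and then undergo β-elimination; the allylic C9 hydrogen may transfer to the vinyl radical; or trans selectivity at C7 may be insufficient. Fallback: a polar, stereospecific closure of the same bond. It sets out from 14: alkylation with 2,3-dibromopropene (NaH, THF) should give the 2-bromoallyl ether F3; bromine–lithium exchange (t-BuLi, Et2O, −78 °C) and BF3·OEt2-assisted 5-exo-tet opening of the epoxide at C7 by the vinyllithium, with inversion at C7 (the trans arrangement, starting from the anti epoxy alcohol), rejoins the route at 17.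

Step 16 (allylic oxidation). Oxidation may spread to the other allylic positions (C2, C9, side-chain methyl), or the exocyclic olefin may migrate into the ring on long exposure to the chromium reagent. Fallback: carry C12 through the key step at the acetal oxidation level. It sets out from 14: transacetalisation with 3,3-diethoxyprop-1-yne (PPTS, benzene, removal of ethanol) should give the mixed propynal acetal F4 (both epimers at the acetal carbon); the same Cp2TiCl cyclization should give the 2-ethoxy-3-methyleneoxolane alcohol F5; Yamaguchi esterification with 23 should give the ester F6; Jones oxidation (CrO3, H2SO4, acetone, 0 °C) of the cyclic acetal rejoins the route at 26.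

**Further compounds**
F1 | step 17 | bicyclic methyleneoxolane cyclodecenol (ring A closed; free C8 hydroxyl; C3 silyl ether) | C=C1CO[C@@H]2C[C@@H](C)[C@@H](O[Si](C)(C)C(C)(C)C)C/C=C(/C)C[C@@H](O)[C@@H]12
F2 | step 17 | (E)-2-(acetoxymethyl)but-2-enoate ester of F1 at the C8 hydroxyl | C=C1CO[C@@H]2C[C@@H](C)[C@@H](O[Si](C)(C)C(C)(C)C)C/C=C(/C)C[C@@H](OC(=O)/C(=C/C)COC(C)=O)[C@@H]12
F3 | step 11 | 2-bromoprop-2-en-1-yl ether of 14 at the C6 hydroxyl | C=C(C)C[C@H]1O[C@@H]1[C@H](OCC(Br)=C)C[C@@H](C)[C@@H](O[Si](C)(C)C(C)(C)C)CC=C
F4 | step 16 | mixed ethyl propynal acetal of 14 at the C6 hydroxyl (epimers at the acetal carbon) | C=C(C)C[C@H]1O[C@@H]1[C@H](OC(OCC)C#C)C[C@@H](C)[C@@H](O[Si](C)(C)C(C)(C)C)CC=C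
F5 | step 16 | 2-ethoxy analogue of 17 (2-ethoxy-3-methyleneoxolane alcohol; epimers at the acetal carbon) | C=C1C(OCC)O[C@H](C[C@@H](C)[C@@H](O[Si](C)(C)C(C)(C)C)CC=C)[C@H]1[C@H](O)CC(C)=C
F6 | step 16 | (E)-2-(acetoxymethyl)but-2-enoate ester of F5 at the C8 hydroxyl | C=C1C(OCC)O[C@H](C[C@@H](C)[C@@H](O[Si](C)(C)C(C)(C)C)CC=C)[C@H]1[C@H](OC(=O)/C(=C/C)COC(C)=O)CC(C)=C
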